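Ring B is read as a 4-substituted cyclohexanone: the phenolic carbon C4 is the carbonyl, C3 and C5 are its two equivalent α-methylenes, and C1 carries the three-carbon chain. One double Claisen–Schmidt condensation with prenal forms the C3–C1'' and C5–C1'' bonds as exocyclic E-dienylidene units, so the 3,5-diprenyl pattern is set with no phenol prenylation. A later shift of both alkenes into the ring unveils the phenol. The precursor is the symmetric 3-(4-oxocyclohexyl)propanoyl skeleton, carried as its Weinreb amide and not as the free acid, so that the acyl carbon is already armed for union with lithiated tris-MOM-phloroglucinol (ring A).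

Key step: step 4

Remark: the cyclohexanol from the hydrogenation is carried on as its cis/trans mixture, since the oxidation that follows erases the difference.

Step 1
Reactants: 1 3-(4-hydroxyphenyl)propanoic acid (phloretic acid)
Product: 2 3-(4-hydroxycyclohexyl)propanoic acid (cis/trans mixture)
Conditions: H2 (5 bar), 5% Rh/Al2O3, EtOH, 50 °C
Reagents that add atoms: none
Why: Heterogeneous arene hydrogenation over rhodium saturates the phenol ring under mild pressure with little C–O hydrogenolysis and leaves the carboxylic acid alone; hydrogen comes mainly from one face to give chiefly the cis isomer, which is of no consequence because the carbinol carbon becomes the carbonyl in step 2.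

Step 2
Reactants: 2 3-(4-hydroxycyclohexyl)propanoic acid (cis/trans mixture)
Product: 3 3-(4-oxocyclohexyl)propanoic acid
Conditions: NaOCl (aq., 1.2 equiv), AcOH, 0 °C to rt
Reagents that add atoms: none
Why: Hypochlorite oxidation of a secondary alcohol in acetic acid (Stevens conditions) should give the same ketone from both isomers, and the carboxylic acid and the saturated ring offer nothing else to oxidise.

Step 3
Reactants: 3 3-(4-oxocyclohexyl)propanoic acid
Product: 5 N-methoxy-N-methyl-3-(4-oxocyclohexyl)propanamide, via acyl imidazolide 4 (not isolated)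
Conditions: CDI (1.1 equiv), CH2Cl2, rt; then MeNHOMe·HCl (1.3 equiv), rt
Reagents that add atoms: N,O-dimethylhydroxylamine hydrochloride, CNOC.Cl
Why: CDI activation gives the acyl imidazolide 4, which is aminolysed by N,O-dimethylhydroxylamine (Weinreb amide formation); the ketone is untouched because a secondary hydroxylamine cannot form an oxime.

Step 4
Reactants: 5 N-methoxy-N-methyl-3-(4-oxocyclohexyl)propanamide; 6 3-methylbut-2-enal (prenal)
Product: 8 N-methoxy-N-methyl-3-[(3E,5E)-3,5-bis(3-methylbut-2-en-1-ylidene)-4-oxocyclohexyl]propanamide, via mono-dienylidene ketone 7 (not isolated)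
Conditions: NaOH (2 M aq., 0.5 equiv), EtOH, 0 °C to rt; 6 (2.6 equiv) added over 6 h; light excluded
Reagents that add atoms: none
Why: Hydroxide reversibly forms the ketone enolate, which adds 1,2 to the aldehyde carbon of prenal and loses water by E1cB to the conjugated dienone 7, and the sequence then repeats at the second, symmetry-equivalent α-methylene. The closest known reaction type is the double Claisen–Schmidt condensation of cyclohexanones with enals such as cinnamaldehyde, together with the base-mediated condensation of β,β-disubstituted enals with ketones. No ring is closed and no stereocentre is created; the only stereochemical element is the alkene geometry, which should settle as E,E because that is the thermodynamically preferred geometry of 2-alkylidenecyclohexanones and the dehydration is reversible enough to reach it. The step needs cross-condensation to beat self-condensation of prenal: the self-reaction is second order in aldehyde, so slow addition to the ketone enolate suppresses it, and the β,β-dimethyl terminus blocks conjugate addition. Site selectivity is secured by the substrate, since the two ring α-methylenes are the only carbons acidic enough under hydroxide, the amide α-CH2 being far less acidic.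

Step 5
Reactants: 8 N-methoxy-N-methyl-3-[(3E,5E)-3,5-bis(3-methylbut-2-en-1-ylidene)-4-oxocyclohexyl]propanamide
Product: 10 3-[4-hydroxy-3,5-bis(3-methylbut-2-en-1-yl)phenyl]-N-methoxy-N-methylpropanamide, via cyclohexa-2,5-dienone tautomer 9 (not isolated)
Conditions: RhCl3·3H2O (5 mol%), EtOH, 75 °C, Ar
Reagents that add atoms: none
Why: Proposed new method: an Rh–H species generated from RhCl3 and ethanol should add across each exocyclic enone with hydrogen going to the exocyclic β-carbon (C1'') and rhodium to the ring α-carbon as an oxa-allyl, and β-hydride elimination from the neighbouring ring CH2 then places the double bond in the ring and leaves each side chain as a prenyl group; after both shifts the cyclohexa-2,5-dienone 9 tautomerises to the phenol, the gain in aromaticity making the process irreversible, while the hindered trisubstituted alkene of each new prenyl group is a poor ligand for further hydride walking; the closest known reaction type is the rhodium-catalysed isoaromatisation of 2,6-dibenzylidenecyclohexanones to 2,6-dibenzylphenols (exocyclic-to-endocyclic alkene migration).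

Step 6
Reactants: 11 phloroglucinol (benzene-1,3,5-triol)
Product: 12 1,3,5-tris(methoxymethoxy)benzene
Conditions: NaH (3.3 equiv), DMF, 0 °C; MOMCl (3.3 equiv), 0 °C to rt
Reagents that add atoms: chloromethyl methyl ether (MOMCl), COCCl
Why: Williamson-type O-alkylation of the phenoxides with the hard electrophile MOMCl should give the tris-acetal ether, three equivalents of base and reagent exhausting the three equivalent hydroxyls.

Step 7
Reactants: 10 3-[4-hydroxy-3,5-bis(3-methylbut-2-en-1-yl)phenyl]-N-methoxy-N-methylpropanamide; 12 1,3,5-tris(methoxymethoxy)benzene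
Product: 15 3-[4-hydroxy-3,5-bis(3-methylbut-2-en-1-yl)phenyl]-1-[2,4,6-tris(methoxymethoxy)phenyl]propan-1-one, via aryllithium 13 (not isolated), via tetrahedral lithium adduct 14 (not isolated)
Conditions: 12 (2.7 equiv), n-BuLi (2.5 equiv), THF, 0 °C; then 10, −78 to 0 °C; NH4Cl (aq.)
Reagents that add atoms: none
Why: Directed ortho-metalation of 12 at the position flanked by two OMOM groups gives 13, whose first equivalent deprotonates the phenol of 10 and whose further equivalents add to the amide (Weinreb ketone synthesis); the chelated adduct 14 survives until the aqueous quench, so no second addition occurs, and the slight excess of 12 over n-BuLi leaves no alkyllithium to compete.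

Step 8
Reactants: 15 3-[4-hydroxy-3,5-bis(3-methylbut-2-en-1-yl)phenyl]-1-[2,4,6-tris(methoxymethoxy)phenyl]propan-1-one
Product: 16 4,2',4',6'-tetrahydroxy-3,5-diprenyldihydrochalcone, that is 3-[4-hydroxy-3,5-bis(3-methylbut-2-en-1-yl)phenyl]-1-(2,4,6-trihydroxyphenyl)propan-1-one
Conditions: HCl (3 M aq.), MeOH, 40 °C
Reagents that add atoms: none
Why: Acid-catalysed acetal exchange with methanol (MOM ether cleavage) should remove all three groups, the two ortho to the ketone fastest, and dilute acid at mild temperature is chosen so that the ring B phenol does not add to its neighbouring prenyl alkenes.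

Compound list
1 | 3-(4-hydroxyphenyl)propanoic acid (phloretic acid) | OC(=O)CCc1ccc(O)cc1 | starting material
2 | 3-(4-hydroxycyclohexyl)propanoic acid (cis/trans mixture, configuration not assigned) | OC(=O)CCC1CCC(O)CC1 | intermediate
3 | 3-(4-oxocyclohexyl)propanoic acid | OC(=O)CCC1CCC(=O)CC1 | intermediate
4 | 1-(1H-imidazol-1-yl)-3-(4-oxocyclohexyl)propan-1-one (acyl imidazolide, not isolated) | O=C1CCC(CCC(=O)n2ccnc2)CC1 | intermediate
5 | N-methoxy-N-methyl-3-(4-oxocyclohexyl)propanamide | CON(C)C(=O)CCC1CCC(=O)CC1 | intermediate
6 | 3-methylbut-2-enal (prenal) | CC(C)=CC=O | starting material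
7 | N-methoxy-N-methyl-3-[(3E)-3-(3-methylbut-2-en-1-ylidene)-4-oxocyclohexyl]propanamide (racemic, not isolated) | CON(C)C(=O)CCC1CCC(=O)/C(=C/C=C(C)C)C1 | intermediate
8 | N-methoxy-N-methyl-3-[(3E,5E)-3,5-bis(3-methylbut-2-en-1-ylidene)-4-oxocyclohexyl]propanamide | CON(C)C(=O)CCC1C/C(=C\C=C(C)C)C(=O)/C(=C/C=C(C)C)C1 | intermediate
9 | N-methoxy-N-methyl-3-[3,5-bis(3-methylbut-2-en-1-yl)-4-oxocyclohexa-2,5-dien-1-yl]propanamide (not isolated) | CON(C)C(=O)CCC1C=C(CC=C(C)C)C(=O)C(CC=C(C)C)=C1 | intermediate
10 | 3-[4-hydroxy-3,5-bis(3-methylbut-2-en-1-yl)phenyl]-N-methoxy-N-methylpropanamide | CON(C)C(=O)CCc1cc(CC=C(C)C)c(O)c(CC=C(C)C)c1 | intermediate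
11 | phloroglucinol (benzene-1,3,5-triol) | Oc1cc(O)cc(O)c1 | starting material
12 | 1,3,5-tris(methoxymethoxy)benzene | COCOc1cc(OCOC)cc(OCOC)c1 | intermediate
13 | [2,4,6-tris(methoxymethoxy)phenyl]lithium (not isolated) | [Li]c1c(OCOC)cc(OCOC)cc1OCOC | intermediate
14 | dilithium salt of the tetrahedral adduct of 13 with 10, alkoxide and phenoxide (not isolated) | CON(C)C([O-])(CCc1cc(CC=C(C)C)c([O-])c(CC=C(C)C)c1)c1c(OCOC)cc(OCOC)cc1OCOC.[Li+].[Li+] | intermediate
15 | 3-[4-hydroxy-3,5-bis(3-methylbut-2-en-1-yl)phenyl]-1-[2,4,6-tris(methoxymethoxy)phenyl]propan-1-one | COCOc1cc(OCOC)c(C(=O)CCc2cc(CC=C(C)C)c(O)c(CC=C(C)C)c2)c(OCOC)c1 | intermediate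
16 | 4,2',4',6'-tetrahydroxy-3,5-diprenyldihydrochalcone | CC(C)=CCc1cc(CCC(=O)c2c(O)cc(O)cc2O)cc(CC=C(C)C)c1O | target

Total step count: 8. Longest linear sequence: 7 steps (steps 1 to 5, then 7 and 8); step 6 is a one-step branch that prepares the ring A partner.

Steps most likely to fail

Step 5 (proposed new method). What may go wrong:
- Hydride delivery at the far end of the diene, or continued hydride walking, would move the side-chain alkene into conjugation with the new arene.
- E-to-Z isomerisation of the dienone would open an oxa-6π electrocyclisation to a 2H-pyran.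
- Acid released from the catalyst could close the fresh phenol onto a prenyl alkene.
- The catalyst could be held as a stable allyl complex.

Fallback, known chemistry, setting out from 1 and coming back at 10: the cyclohexanone construction is given up and the prenyl groups are put directly on the phenol. Acid 1 is coupled with N,O-dimethylhydroxylamine hydrochloride (EDC·HCl, HOBt, Et3N, CH2Cl2) to give N-methoxy-N-methyl-3-(4-hydroxyphenyl)propanamide F1. Its sodium phenoxide (NaH, toluene) is then alkylated with 1-bromo-3-methylbut-2-ene (2.2 equiv). In this non-polar medium phenoxides alkylate at carbon, and with the para position blocked both ortho positions should take a prenyl group to give 10. The price is separation from O-prenylated and mono-prenylated material.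

Step 4 (key step). What may go wrong:
- Self-condensation of prenal through its dienolate could outrun the cross-aldol.
- The reaction could stall after the first condensation.
- Deprotonation of the product at its terminal methyl groups could lead to oligomers.
- The amide could be slowly hydrolysed.

Fallback, setting out from 5 and coming back at 8: the two condensations are run one at a time as directed aldol reactions. The kinetic lithium enolate of 5 (LiN(i-Pr)2, THF, −78 °C) is treated with 6 to give N-methoxy-N-methyl-3-[3-(1-hydroxy-3-methylbut-2-en-1-yl)-4-oxocyclohexyl]propanamide F2 as a diastereomer mixture. MsCl/Et3N converts it into the allylic methanesulfonate F3, which eliminates in the flask on addition of DBU to the E-dienone 7, now isolated. Enolisation of 7 at its remaining α-methylene in the same way and addition to 6 gives the second aldol adduct F4, whose methanesulfonate F5 eliminates to 8. Prenal is consumed at −78 °C by a preformed enolate and never sits with base under equilibrating conditions.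

Step 8. What may go wrong:
- Acid-catalysed closure of the ring B phenol onto an adjacent prenyl alkene (chroman formation).
- Markovnikov addition of methanol or HCl to the prenyl alkenes.
- Incomplete cleavage of the para MOM ether under conditions mild enough to avoid the first two.

Fallback, setting out from 11 (with 10 as partner) and coming back at 16: the acid-labile groups are replaced by fluoride-labile ones. Phloroglucinol 11 with SEMCl/NaH in DMF gives 1,3,5-tris{[2-(trimethylsilyl)ethoxy]methoxy}benzene F6. Ortho-lithiation with n-BuLi in THF gives {2,4,6-tris{[2-(trimethylsilyl)ethoxy]methoxy}phenyl}lithium F7, which adds to 10 through the tetrahedral lithium adduct F8. Aqueous quench gives 3-[4-hydroxy-3,5-bis(3-methylbut-2-en-1-yl)phenyl]-1-{2,4,6-tris{[2-(trimethylsilyl)ethoxy]methoxy}phenyl}propan-1-one F9. Bu4NF in THF/DMPU at 60 °C then removes the three SEM groups under non-acidic conditions to give 16.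

Further compounds
F1 | step 5 | N-methoxy-N-methyl-3-(4-hydroxyphenyl)propanamide | CON(C)C(=O)CCc1ccc(O)cc1
F2 | step 4 | N-methoxy-N-methyl-3-[3-(1-hydroxy-3-methylbut-2-en-1-yl)-4-oxocyclohexyl]propanamide (diastereomer mixture) | CON(C)C(=O)CCC1CCC(=O)C(C1)C(O)C=C(C)C
F3 | step 4 | methanesulfonate of F2 (not isolated) | CON(C)C(=O)CCC1CCC(=O)C(C1)C(OS(C)(=O)=O)C=C(C)C
F4 | step 4 | N-methoxy-N-methyl-3-[(3E)-5-(1-hydroxy-3-methylbut-2-en-1-yl)-3-(3-methylbut-2-en-1-ylidene)-4-oxocyclohexyl]propanamide (diastereomer mixture) | CON(C)C(=O)CCC1CC(C(O)C=C(C)C)C(=O)/C(=C/C=C(C)C)C1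
F5 | step 4 | methanesulfonate of F4 (not isolated) | CON(C)C(=O)CCC1CC(C(OS(C)(=O)=O)C=C(C)C)C(=O)/C(=C/C=C(C)C)C1
F6 | step 8 | 1,3,5-tris{[2-(trimethylsilyl)ethoxy]methoxy}benzene | C[Si](C)(C)CCOCOc1cc(OCOCC[Si](C)(C)C)cc(OCOCC[Si](C)(C)C)c1
F7 | step 8 | {2,4,6-tris{[2-(trimethylsilyl)ethoxy]methoxy}phenyl}lithium (not isolated) | [Li]c1c(OCOCC[Si](C)(C)C)cc(OCOCC[Si](C)(C)C)cc1OCOCC[Si](C)(C)C
F8 | step 8 | dilithium salt of the tetrahedral adduct of F7 with 10 (not isolated) | CON(C)C([O-])(CCc1cc(CC=C(C)C)c([O-])c(CC=C(C)C)c1)c1c(OCOCC[Si](C)(C)C)cc(OCOCC[Si](C)(C)C)cc1OCOCC[Si](C)(C)C.[Li+].[Li+]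
F9 | step 8 | 3-[4-hydroxy-3,5-bis(3-methylbut-2-en-1-yl)phenyl]-1-{2,4,6-tris{[2-(trimethylsilyl)ethoxy]methoxy}phenyl}propan-1-one | C[Si](C)(C)CCOCOc1cc(OCOCC[Si](C)(C)C)c(C(=O)CCc2cc(CC=C(C)C)c(O)c(CC=C(C)C)c2)c(OCOCC[Si](C)(C)C)c1
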